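## Retrosynthetic overview

1. The last bond cut is the side-chain ester C–O. This gives a bicyclic diol (hydroheptelidic acid as its 2-(trimethylsilyl)ethyl ester) and bis-silylated gliocladic acid. One fluoride step then frees all protected groups.
2. The key C–C bond in both halves is the one that builds the CH=C(CH2OH)CO2R unit. It comes from an intermolecular aldol addition of a 3-hydroxypropanoate dianion to a ring aldehyde, followed by β-elimination.
3. Both ring aldehydes come from one enol triflate, made by trans conjugate vinylation of (S)-cryptone. Cryptone comes from isovaleraldehyde and methyl vinyl ketone by organocatalytic Michael addition and aldol condensation.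
4. In the bicyclic half, the tertiary C–OH is set by Sharpless epoxidation and epoxide-to-allylic-alcohol opening. The lactone carbon is delivered syn to that OH by a silicon-tethered radical, and the side-chain carbon is set by equilibration.
5. Ring order: cyclohexene (steps 1–2), then a temporary oxasilolane, then a temporary γ-lactone, then the seven-membered oxepinone. The second cyclohexene ring is carried through unchanged.

**Assumption:** the (S)-prolinol ether gives (S)-3 by the usual enamine shielding model. The rotation of 4 is checked before going on ((S)-cryptone is dextrorotatory), and the enantiomeric catalyst is equally available.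

**Locants in descriptive names:** C1 carries the CH2O group, C2 is the next ring carbon, C3 carries the side chain or its precursor, and C4 carries the isopropyl group.

**Abbreviations:** TBS = tert-butyldimethylsilyl, TMSE = 2-(trimethylsilyl)ethyl, Tf = trifluoromethanesulfonyl.

## Route

**Step 1**
Reactants: 1 3-methylbutanal; 2 but-3-en-2-one
Product: 3 (2S)-2-isopropyl-5-oxohexanal
Conditions: (S)-2-[methoxy(diphenyl)methyl]pyrrolidine (5 mol %), ethyl 3,4-dihydroxybenzoate (20 mol %), neat, 4 °C
Reagents that add atoms: none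
Why: This is an enamine-catalysed intermolecular Michael addition; the diphenylmethoxymethyl group shields one enamine face, so the new C–C bond sets the S centre (later C4).

**Step 2**
Reactants: 3 (2S)-2-isopropyl-5-oxohexanal
Product: 4 (S)-cryptone [(4S)-4-isopropylcyclohex-2-en-1-one]
Conditions: 0.1 M aq KOH, Bu4NOH (cat.), Et2O–THF, reflux
Reagents that add atoms: none
Why: This intramolecular aldol condensation closes the six-membered enone, and the stereocentre ends up γ to the carbonyl and is retained.

**Step 3**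
Reactants: 4 (S)-cryptone; 5 vinylmagnesium bromide
Product: 6 {[(3S,4S)-3-ethenyl-4-isopropylcyclohex-1-en-1-yl]oxy}trimethylsilane
Conditions: CH2=CHMgBr, CuBr·SMe2 (10 mol %), Me3SiCl, DMPU, THF, −78 °C; Et3N, cold aq NaHCO3
Reagents that add atoms: chlorotrimethylsilane C[Si](C)(C)Cl
Why: In this copper-catalysed, silyl-chloride-accelerated conjugate addition the vinyl group enters anti to the isopropyl group (trans product), and the enolate is trapped regiospecifically at C1/C2.

**Step 4**
Reactants: 6 silyl enol ether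
Product: 8 (3S,4S)-3-ethenyl-4-isopropylcyclohex-1-en-1-yl trifluoromethanesulfonate, via lithium enolate 7 (not isolated)
Conditions: MeLi, THF, 0 °C; then N-(5-chloropyridin-2-yl)bis(trifluoromethanesulfonimide), −78 to 0 °C; aq NH4Cl
Reagents that add atoms: methyllithium [Li]C (lithium only in 7); N-(5-chloropyridin-2-yl)bis(trifluoromethanesulfonimide) Clc1ccc(nc1)N(S(=O)(=O)C(F)(F)F)S(=O)(=O)C(F)(F)F
Why: Silicon–lithium exchange releases the regiodefined enolate without equilibration, and O-triflation fixes the C1=C2 double bond.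

**Step 5**
Reactants: 8 enol triflate
Product: 9 (3S,4S)-3-formyl-4-isopropylcyclohex-1-en-1-yl trifluoromethanesulfonate
Conditions: OsO4 (2 mol %), NaIO4, 2,6-lutidine, dioxane–H2O, rt
Reagents that add atoms: sodium periodate [Na+].[O-]I(=O)(=O)=O
Why: Lemieux–Johnson cleavage attacks only the monosubstituted vinyl group, because the enol triflate alkene is too electron-poor for osmylation.

**Step 6**
Reactants: 9 aldehyde; 10 methyl 3-hydroxypropanoate
Product: 12 methyl 3-hydroxy-2-(hydroxymethyl)-3-[(1S,6S)-6-isopropyl-3-(trifluoromethylsulfonyloxy)cyclohex-2-en-1-yl]propanoate (diastereomer mixture at the two new centres), via ester dianion 11 (not isolated)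
Conditions: 10, LiN(iPr)2 (2.1 equiv per 10), THF, −78 to −40 °C; 9, −78 °C; AcOH quench at −78 °C
Reagents that add atoms: lithium diisopropylamide [Li+].CC(C)[N-]C(C)C (lithium only in 11)
Why: This is an intermolecular aldol addition of a β-alkoxide ester enolate, which cannot β-eliminate because oxide is no leaving group; both new centres are erased in step 9.

**Step 7**
Reactants: 12 aldol triflate; 13 (tributylstannyl)methanol
Product: 14 methyl 3-hydroxy-2-(hydroxymethyl)-3-[(1S,6S)-3-(hydroxymethyl)-6-isopropylcyclohex-2-en-1-yl]propanoate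
Conditions: Pd(PPh3)4 (5 mol %), LiCl, dioxane, 95 °C
Reagents that add atoms: none
Why: Stille hydroxymethylation of the vinyl triflate leaves the alkene position unchanged, and free hydroxyl groups are tolerated.

**Step 8**
Reactants: 14 triol
Product: 15 methyl 2-[(TBS-oxy)methyl]-3-hydroxy-3-[(1S,6S)-3-[(TBS-oxy)methyl]-6-isopropylcyclohex-2-en-1-yl]propanoate
Conditions: t-BuMe2SiCl (2.2 equiv), imidazole, DMF, 0 °C
Reagents that add atoms: tert-butyldimethylsilyl chloride CC(C)(C)[Si](C)(C)Cl
Why: Silylation is selective for the two primary alcohols, because the flanked secondary carbinol reacts much more slowly.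

**Step 9**
Reactants: 15 bis-silyl ether
Product: 17 methyl (2E)-2-[(TBS-oxy)methyl]-3-[(1S,6S)-3-[(TBS-oxy)methyl]-6-isopropylcyclohex-2-en-1-yl]prop-2-enoate, via mesylate 16 (not isolated)
Conditions: MsCl, Et3N, CH2Cl2, 0 °C; then DBU, rt
Reagents that add atoms: methanesulfonyl chloride CS(=O)(=O)Cl (stays only in 16)
Why: Mesylation is followed by E1cB elimination through the ester enolate, so both diastereomers converge on the E alkene (ring trans to the ester) that minimises allylic strain.

**Step 10**
Reactants: 17 methyl ester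
Product: 18 (2E)-2-[(TBS-oxy)methyl]-3-[(1S,6S)-3-[(TBS-oxy)methyl]-6-isopropylcyclohex-2-en-1-yl]prop-2-enoic acid (bis-TBS gliocladic acid)
Conditions: KOSiMe3, THF, rt; cold 0.5 M HCl
Reagents that add atoms: none
Why: Anhydrous silanolate cleavage of the methyl ester spares the silyl ethers and the alkene geometry.

**Step 11**
Reactants: 8 enol triflate; 13 (tributylstannyl)methanol
Product: 19 [(3S,4S)-3-ethenyl-4-isopropylcyclohex-1-en-1-yl]methanol
Conditions: Pd(PPh3)4 (5 mol %), LiCl, dioxane, 95 °C
Reagents that add atoms: none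
Why: Stille hydroxymethylation gives the allylic alcohol needed for reagent-controlled epoxidation.

**Step 12**
Reactants: 19 allylic alcohol
Product: 20 [(1S,4S,5S,6S)-5-ethenyl-4-isopropyl-7-oxabicyclo[4.1.0]heptan-1-yl]methanol (epoxide oxygen cis to vinyl, trans to isopropyl)
Conditions: Ti(OiPr)4 (10 mol %), L-(+)-diethyl tartrate (12 mol %), t-BuOOH, 4 Å sieves, CH2Cl2, −20 °C
Reagents that add atoms: tert-butyl hydroperoxide CC(C)(C)OO
Why: In this Sharpless asymmetric epoxidation the L-(+)-tartrate catalyst gives the S configuration at the carbinol-bearing epoxide carbon by reagent control, and the isolated vinyl group is inert.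

**Step 13**
Reactants: 20 epoxy alcohol
Product: 21 TBS ether of 20
Conditions: t-BuMe2SiCl, imidazole, CH2Cl2, 0 °C to rt
Reagents that add atoms: tert-butyldimethylsilyl chloride CC(C)(C)[Si](C)(C)Cl
Why: Mild silylation blocks Payne rearrangement and protects the future acylation site.

**Step 14**
Reactants: 21 epoxy silyl ether
Product: 23 (3R,6S)-3-[(TBS-oxy)methyl]-3-hydroxy-6-isopropylcyclohex-1-ene-1-carbaldehyde, via epoxy aldehyde 22 (not isolated)
Conditions: OsO4 (2 mol %), NaIO4, 2,6-lutidine, dioxane–H2O, rt; extraction; then DBU (0.2 equiv), CH2Cl2, 0 °C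
Reagents that add atoms: sodium periodate [Na+].[O-]I(=O)(=O)=O
Why: Lemieux–Johnson cleavage is followed by E1cB opening of the β,γ-epoxy aldehyde; only the C2–O bond breaks, so the tertiary C1–O centre keeps the configuration set in step 12.

**Step 15**
Reactants: 23 γ-hydroxy enal
Product: 24 (3R,6S)-3-{[(bromomethyl)dimethylsilyl]oxy}-3-[(TBS-oxy)methyl]-6-isopropylcyclohex-1-ene-1-carbaldehyde
Conditions: BrCH2SiMe2Cl, Et3N, DMAP (cat.), CH2Cl2, 0 °C to rt
Reagents that add atoms: (bromomethyl)chlorodimethylsilane C[Si](C)(Cl)CBr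
Why: Silyl ether formation attaches a one-carbon radical precursor to the tertiary oxygen.

**Step 16**
Reactants: 24 bromomethylsilyl ether
Product: 25 cis-fused 2,2-dimethyl-1,2-oxasilolane aldehyde (C1 R, C2 S, C3 S, C4 S; O–Si–CH2 bridge from C1–O to C2, CHO on C3 trans to isopropyl)
Conditions: Bu3SnH (slow addition), AIBN (cat.), benzene (0.01 M), reflux; then DBU (cat.), CH2Cl2, rt
Reagents that add atoms: none
Why: In this Nishiyama–Stork 5-exo radical cyclisation onto the enal β-carbon the tether forces the new C2–C bond syn to the C1 oxygen. DBU then equilibrates C3 to the equatorial aldehyde, because an axial CHO would be syn-axial to CH2OTBS.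

**Step 17**
Reactants: 25 oxasilolane aldehyde
Product: 26 dimethyl acetal of 25 (C1 R, C2 S, C3 S, C4 S)
Conditions: MeOSiMe3, Me3SiOTf (5 mol %), CH2Cl2, −78 °C
Reagents that add atoms: methoxytrimethylsilane CO[Si](C)(C)C
Why: Aprotic Noyori acetalisation masks the aldehyde without opening the siloxane or touching the TBS ether.

**Step 18**
Reactants: 26 acetal
Product: 27 (C1 R, C2 R, C3 S, C4 S)-1-[(TBS-oxy)methyl]-3-(dimethoxymethyl)-2-(hydroxymethyl)-4-isopropylcyclohexan-1-ol
Conditions: 30% H2O2, KF, KHCO3, THF–MeOH, rt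
Reagents that add atoms: hydrogen peroxide OO
Why: Tamao oxidation turns the C–Si bond into C–OH and frees the tertiary alcohol, giving the syn 1,3-diol.

**Step 19**
Reactants: 27 diol
Product: 28 (C1 R, C2 S, C3 S, C4 S) β-hydroxy acid (CO2H on C2)
Conditions: TEMPO (cat.), NaClO2, NaOCl (cat.), pH 6.7 phosphate buffer–MeCN, 35 °C
Reagents that add atoms: sodium chlorite [Na+].[O-]Cl=O
Why: Buffered TEMPO/chlorite oxidation takes the only primary alcohol to the acid, and near neutral pH the transient aldehyde does not epimerise and the acetal survives.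

**Step 20**
Reactants: 28 acid
Product: 29 methyl ester of 28
Conditions: Me3SiCHN2, toluene–MeOH, 0 °C
Reagents that add atoms: (trimethylsilyl)diazomethane C[Si](C)(C)C=[N+]=[N-]
Why: Neutral O-methylation of the carboxylic acid leaves the stereocentres untouched.

**Step 21**
Reactants: 29 acetal ester
Product: 30 methyl (C1 R, C2 S, C3 S, C4 S)-1-hydroxy-1-[(TBS-oxy)methyl]-3-formyl-4-isopropylcyclohexane-2-carboxylate
Conditions: PPTS, acetone–H2O, 45 °C
Reagents that add atoms: water O
Why: Mild acetal hydrolysis releases the aldehyde, the hindered TBS ether survives, and the equatorial aldehyde is also the thermodynamic C3 epimer.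

**Step 22**
Reactants: 10 methyl 3-hydroxypropanoate; 31 2-(trimethylsilyl)ethanol
Product: 32 2-(trimethylsilyl)ethyl 3-hydroxypropanoate
Conditions: Ti(OiPr)4 (5 mol %), toluene, 100 °C, MeOH distilled off
Reagents that add atoms: none
Why: Titanate-catalysed transesterification is driven to completion by removal of methanol.

**Step 23**
Reactants: 30 aldehyde ester; 32 TMSE 3-hydroxypropanoate
Product: 35 cis-fused γ-lactone (C2–C(=O)–O–CH[CH(CH2OH)CO2TMSE]–C3; ring centres C1 R, C2 S, C3 S, C4 S; mixture at the two new centres), via ester dianion 33 (not isolated), via aldol adduct 34 (not isolated)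
Conditions: 32 (3 equiv), LiN(iPr)2 (6.2 equiv), THF, −78 to −40 °C; 30, −78 °C; AcOH quench at −78 °C; then PPTS (cat.), CH2Cl2, rt
Reagents that add atoms: lithium diisopropylamide [Li+].CC(C)[N-]C(C)C (lithium only in 33)
Why: Intermolecular aldol addition occurs at the aldehyde, which reacts faster than the ester. The new carbinol then lactonises onto the cis C2 ester, which turns it into a leaving group, and the cold quench avoids retro-aldol of the tertiary alkoxide.

**Step 24**
Reactants: 35 γ-lactone
Product: 36 seco acid (C1 R, C2 S, C3 R, C4 S; C2–CO2H, C3–CH=C(CH2OH)CO2TMSE with E geometry)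
Conditions: DBU (3 equiv), toluene, rt; citric acid work-up
Reagents that add atoms: none
Why: E1cB elimination of the lactone carboxylate through the ester enolate lets both diastereomers converge on the E alkene, which places CH2OH cis to the ring.

**Step 25**
Reactants: 36 seco acid
Product: 37 TMSE (5aR,6S,9R,9aS)-9-[(TBS-oxy)methyl]-9-hydroxy-6-isopropyl-1-oxo-1,3,5a,6,7,8,9,9a-octahydro-2-benzoxepine-4-carboxylate
Conditions: 2-methyl-6-nitrobenzoic anhydride, DMAP, CH2Cl2 (2 mM, slow addition), rt
Reagents that add atoms: none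
Why: In this Shiina lactonisation the alkene geometry and the cis C2/C3 arrangement hold the primary allylic OH next to the activated acyl group, and the tertiary OH does not compete.

**Step 26**
Reactants: 37 silyl ether
Product: 38 TMSE (5aR,6S,9R,9aS)-9-hydroxy-9-(hydroxymethyl)-6-isopropyl-1-oxo-1,3,5a,6,7,8,9,9a-octahydro-2-benzoxepine-4-carboxylate
Conditions: HF·pyridine, pyridine, THF, 0 °C to rt
Reagents that add atoms: none
Why: Acidic fluoride removes the TBS ether but not the TMSE ester, and the trans-diaxial CH2OH and lactone carbonyl cannot translactonise.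

**Step 27**
Reactants: 38 diol; 18 bis-TBS gliocladic acid
Product: 39 fully protected target (primary ester; two TBS ethers, one TMSE ester)
Conditions: EDC·HCl, DMAP, CH2Cl2, 0 °C to rt
Reagents that add atoms: none
Why: Steglich-type esterification acylates only the primary alcohol, because the tertiary one is inert.

**Step 28**
Reactants: 39 protected target
Product: 40 (5aR,6S,9R,9aS)-9-hydroxy-9-({[(2E)-2-(hydroxymethyl)-3-[(1S,6S)-3-(hydroxymethyl)-6-isopropylcyclohex-2-en-1-yl]prop-2-enoyl]oxy}methyl)-6-isopropyl-1-oxo-1,3,5a,6,7,8,9,9a-octahydro-2-benzoxepine-4-carboxylic acid (target)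
Conditions: Bu4NF, AcOH (1:1), THF, 0 °C to rt; pH 4 work-up
Reagents that add atoms: none
Why: Buffered fluoride cleaves both TBS ethers and fragments the TMSE ester in one operation, and near-neutral conditions spare the three ester linkages and C9a.

## Compound list

1 | 3-methylbutanal | CC(C)CC=O | starting material
2 | but-3-en-2-one | CC(=O)C=C | starting material
3 | (2S)-2-isopropyl-5-oxohexanal | CC(C)[C@@H](C=O)CCC(C)=O | intermediate
4 | (S)-cryptone | CC(C)[C@@H]1CCC(=O)C=C1 | intermediate
5 | vinylmagnesium bromide | C=C[Mg]Br | starting material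
6 | {[(3S,4S)-3-ethenyl-4-isopropylcyclohex-1-en-1-yl]oxy}trimethylsilane | C=C[C@@H]1C=C(O[Si](C)(C)C)CC[C@H]1C(C)C | intermediate
7 | lithium (3S,4S)-3-ethenyl-4-isopropylcyclohex-1-en-1-olate | C=C[C@@H]1C=C([O-])CC[C@H]1C(C)C.[Li+] | intermediate
8 | (3S,4S)-3-ethenyl-4-isopropylcyclohex-1-en-1-yl triflate | C=C[C@@H]1C=C(OS(=O)(=O)C(F)(F)F)CC[C@H]1C(C)C | intermediate
9 | (3S,4S)-3-formyl-4-isopropylcyclohex-1-en-1-yl triflate | O=C[C@@H]1C=C(OS(=O)(=O)C(F)(F)F)CC[C@H]1C(C)C | intermediate
10 | methyl 3-hydroxypropanoate | COC(=O)CCO | starting material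
11 | dilithium dianion of 10 | COC([O-])=CC[O-].[Li+].[Li+] | intermediate
12 | aldol diol, triflate | COC(=O)C(CO)C(O)[C@@H]1C=C(OS(=O)(=O)C(F)(F)F)CC[C@H]1C(C)C | intermediate
13 | (tributylstannyl)methanol | CCCC[Sn](CO)(CCCC)CCCC | starting material
14 | aldol triol | COC(=O)C(CO)C(O)[C@@H]1C=C(CO)CC[C@H]1C(C)C | intermediate
15 | bis-TBS ether of 14 | COC(=O)C(CO[Si](C)(C)C(C)(C)C)C(O)[C@@H]1C=C(CO[Si](C)(C)C(C)(C)C)CC[C@H]1C(C)C | intermediate
16 | mesylate of 15 | COC(=O)C(CO[Si](C)(C)C(C)(C)C)C(OS(C)(=O)=O)[C@@H]1C=C(CO[Si](C)(C)C(C)(C)C)CC[C@H]1C(C)C | intermediate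
17 | methyl bis-TBS gliocladate (E) | COC(=O)/C(CO[Si](C)(C)C(C)(C)C)=C/[C@@H]1C=C(CO[Si](C)(C)C(C)(C)C)CC[C@H]1C(C)C | intermediate
18 | bis-TBS gliocladic acid (E) | OC(=O)/C(CO[Si](C)(C)C(C)(C)C)=C/[C@@H]1C=C(CO[Si](C)(C)C(C)(C)C)CC[C@H]1C(C)C | intermediate
19 | [(3S,4S)-3-ethenyl-4-isopropylcyclohex-1-en-1-yl]methanol | C=C[C@@H]1C=C(CO)CC[C@H]1C(C)C | intermediate
20 | [(1S,4S,5S,6S)-5-ethenyl-4-isopropyl-7-oxabicyclo[4.1.0]heptan-1-yl]methanol | CC(C)[C@@H]1CC[C@@]2(CO)O[C@H]2[C@H]1C=C | intermediate
21 | TBS ether of 20 | CC(C)[C@@H]1CC[C@@]2(CO[Si](C)(C)C(C)(C)C)O[C@H]2[C@H]1C=C | intermediate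
22 | epoxy aldehyde | CC(C)[C@@H]1CC[C@@]2(CO[Si](C)(C)C(C)(C)C)O[C@H]2[C@H]1C=O | intermediate
23 | (3R,6S)-γ-hydroxy enal | CC(C)[C@@H]1CC[C@](O)(CO[Si](C)(C)C(C)(C)C)C=C1C=O | intermediate
24 | bromomethylsilyl ether of 23 | CC(C)[C@@H]1CC[C@](O[Si](C)(C)CBr)(CO[Si](C)(C)C(C)(C)C)C=C1C=O | intermediate
25 | oxasilolane aldehyde | CC(C)[C@@H]1CC[C@@]2(CO[Si](C)(C)C(C)(C)C)O[Si](C)(C)C[C@H]2[C@H]1C=O | intermediate
26 | oxasilolane dimethyl acetal | CC(C)[C@@H]1CC[C@@]2(CO[Si](C)(C)C(C)(C)C)O[Si](C)(C)C[C@H]2[C@H]1C(OC)OC | intermediate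
27 | 1,3-diol acetal | CC(C)[C@@H]1CC[C@](O)(CO[Si](C)(C)C(C)(C)C)[C@@H](CO)[C@H]1C(OC)OC | intermediate
28 | β-hydroxy acid acetal | CC(C)[C@@H]1CC[C@](O)(CO[Si](C)(C)C(C)(C)C)[C@@H](C(=O)O)[C@H]1C(OC)OC | intermediate
29 | methyl ester acetal | CC(C)[C@@H]1CC[C@](O)(CO[Si](C)(C)C(C)(C)C)[C@@H](C(=O)OC)[C@H]1C(OC)OC | intermediate
30 | aldehyde ester | CC(C)[C@@H]1CC[C@](O)(CO[Si](C)(C)C(C)(C)C)[C@@H](C(=O)OC)[C@H]1C=O | intermediate
31 | 2-(trimethylsilyl)ethanol | C[Si](C)(C)CCO | starting material
32 | TMSE 3-hydroxypropanoate | C[Si](C)(C)CCOC(=O)CCO | intermediate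
33 | dilithium dianion of 32 | C[Si](C)(C)CCOC([O-])=CC[O-].[Li+].[Li+] | intermediate
34 | open aldol adduct | CC(C)[C@@H]1CC[C@](O)(CO[Si](C)(C)C(C)(C)C)[C@@H](C(=O)OC)[C@H]1C(O)C(CO)C(=O)OCC[Si](C)(C)C | intermediate
35 | cis-fused γ-lactone | CC(C)[C@@H]1CC[C@](O)(CO[Si](C)(C)C(C)(C)C)[C@H]2C(=O)OC(C(CO)C(=O)OCC[Si](C)(C)C)[C@@H]12 | intermediate
36 | seco acid (E) | CC(C)[C@@H]1CC[C@](O)(CO[Si](C)(C)C(C)(C)C)[C@@H](C(=O)O)[C@H]1/C=C(/C(=O)OCC[Si](C)(C)C)CO | intermediate
37 | oxepinone, TBS ether, TMSE ester | CC(C)[C@@H]1CC[C@](O)(CO[Si](C)(C)C(C)(C)C)[C@H]2C(=O)OCC(C(=O)OCC[Si](C)(C)C)=C[C@@H]12 | intermediate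
38 | oxepinone diol, TMSE ester | CC(C)[C@@H]1CC[C@](O)(CO)[C@H]2C(=O)OCC(C(=O)OCC[Si](C)(C)C)=C[C@@H]12 | intermediate
39 | protected target | CC(C)[C@@H]1CC[C@](O)(COC(=O)/C(=C/[C@@H]2C=C(CO[Si](C)(C)C(C)(C)C)CC[C@H]2C(C)C)CO[Si](C)(C)C(C)(C)C)[C@H]2C(=O)OCC(C(=O)OCC[Si](C)(C)C)=C[C@@H]12 | intermediate
40 | CNP0361406.4 | CC(C)[C@@H]1CC[C@](O)(COC(=O)/C(=C/[C@@H]2C=C(CO)CC[C@H]2C(C)C)CO)[C@H]2C(=O)OCC(C(=O)O)=C[C@@H]12 | target

## Step count and risks

- **Total step count:** 28.
- **Longest linear sequence:** 21 steps (1–4, 11–21, 23–28).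

**Risk 1, step 6.** Aldehyde 9 is β,γ-unsaturated and α-branched, so the basic dianion may enolise it instead of adding to it.

The fallback sets out from 9 and comes back at 17. It replaces the aldol/elimination pair by olefination and cross-coupling. Aldehyde 9 is treated with methyl bromo(triphenylphosphoranylidene)acetate in CH2Cl2, which gives methyl (2Z)-2-bromo-3-[(1S,6S)-6-isopropyl-3-(trifluoromethylsulfonyloxy)cyclohex-2-en-1-yl]prop-2-enoate F1. A twofold Stille coupling with 13 (Pd(PPh3)4, LiCl, dioxane) then replaces both bromide and triflate with retention of geometry and gives methyl gliocladate F2. Silylation of both alcohols with t-BuMe2SiCl and imidazole gives 17.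

**Risk 2, step 16.** Direct reduction of the C–Br bond, or tin hydride attack on the enal, could compete with cyclisation at a carbon next to a quaternary centre.

**Risk 3, step 25.** Seven-membered ring closure by acyl activation may be slow, and it could cause oligomers or epimerisation at C2.

The fallback sets out from 35 and comes back at 37, bypassing 36. It is a ring expansion by allylic transposition. MsCl and Et3N convert the primary alcohol of 35 into the primary mesylate of the γ-lactone F3. With more Et3N, F3 loses methanesulfonic acid to give the α-methylene ester F4, an O-acylated Baylis–Hillman-type adduct. DABCO in THF adds to the CH2 terminus and expels the carboxylate. The carboxylate then displaces DABCO at the same CH2, so the five-membered lactone expands to the conjugated oxepinone 37.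

## Further compounds

F1 | step 6 | methyl (2Z)-2-bromo-3-[(1S,6S)-6-isopropyl-3-(trifluoromethylsulfonyloxy)cyclohex-2-en-1-yl]prop-2-enoate | COC(=O)/C(Br)=C/[C@@H]1C=C(OS(=O)(=O)C(F)(F)F)CC[C@H]1C(C)C
F2 | step 6 | methyl gliocladate | COC(=O)/C(CO)=C/[C@@H]1C=C(CO)CC[C@H]1C(C)C
F3 | step 25 | primary mesylate of the γ-lactone | CC(C)[C@@H]1CC[C@](O)(CO[Si](C)(C)C(C)(C)C)[C@H]2C(=O)OC(C(COS(C)(=O)=O)C(=O)OCC[Si](C)(C)C)[C@@H]12
F4 | step 25 | α-methylene ester | CC(C)[C@@H]1CC[C@](O)(CO[Si](C)(C)C(C)(C)C)[C@H]2C(=O)OC(C(=C)C(=O)OCC[Si](C)(C)C)[C@@H]12
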